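**Retrosynthetic overview**
1. C9–C10 is cut by a Suzuki–Miyaura union of a dienyl side-chain boronate with a core vinyl iodide. C6–C7 is cut by a Hosomi–Sakurai attack of a gem-disilyl methallyl reagent on the peroxycarbenium ion of a bicyclic C6 methoxy peroxyketal, which sets C6.
2. That peroxyketal contains ring A (1,2-dioxane O–O–C3–C4–C5–C6) and ring B (γ-lactone O–C1–C2–C3–C4). It arises in one operation from a monocyclic cyclobutenyl phosphonoacetate: O3/MeOH puts O–O into the C3=C6 bond (four-membered carbocycle to six-membered ring A), an HWE reaction closes ring B, and an oxa-Michael addition closes ring A on C3.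
3. Enabling feature: C3 and C6, the two peroxide-bearing carbons of ring A, are bridged only by C4–C5, so ring A minus O–O is a cyclobutene. C3 is also the β-carbon of ring B and the neighbour of the C4–O bond, so an ester on that oxygen can turn a C3 aldehyde into a Michael acceptor held on one face.
4. The cyclobutene comes from propyne (C3, C6, 6-CH3), dichloroketene (C4, C5), Me2Zn (4-CH3, by catalytic asymmetric addition, the only external source of chirality) and phosphonoacetic acid (C1, C2).
5. Ring order: cyclobutene, then ring B (as a butenolide), then ring A in its final size.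

Key step: step 11

Locants used below: C1 lactone C=O, C2 CH2, C3 CH(OO), C4 C(CH3)(O), C5 CH2, C6 C(CH3)(OO), C7 CH2, C8(CH3)=C9, C10=C11, C12–C14 (CH2)3, C15=C16–Ph.
Assumption: the sense of induction in step 8 is taken by analogy with other cyclic 2-substituted enones, and the ligand enantiomer is chosen so that the (S)-alcohol results.

**Step 1**
Reactants: 1 hex-5-yn-1-ol
Product: 2 hex-5-ynal
Conditions: TEMPO (cat.), PhI(OAc)2, CH2Cl2, rt
Reagents that add atoms: none
Why: The oxoammonium (TEMPO) oxidation of a primary alcohol stops at the aldehyde and leaves the terminal alkyne untouched.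

**Step 2**
Reactants: 2 hex-5-ynal; 3 diethyl benzylphosphonate
Product: 4 [(1E)-hept-1-en-6-yn-1-yl]benzene
Conditions: NaH, THF, 0 °C to rt
Reagents that add atoms: none
Why: The Horner–Wadsworth–Emmons olefination of an unbranched aldehyde with a benzylphosphonate anion should give the (E)-styrene, because the addition is reversible and the anti-oxaphosphetane collapses faster.

**Step 3**
Reactants: 4 [(1E)-hept-1-en-6-yn-1-yl]benzene
Product: 5 4,4,5,5-tetramethyl-2-[(1E,6E)-7-phenylhepta-1,6-dien-1-yl]-1,3,2-dioxaborolane
Conditions: HBpin, Cp2ZrHCl (cat.), Et3N (cat.), neat, 60 °C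
Reagents that add atoms: pinacolborane, CC1(C)OBOC1(C)C
Why: The zirconium-catalysed syn-hydroboration of a terminal alkyne places boron on the terminal carbon, gives the (E)-alkenylboronate, and is much faster than any reaction at the 1,2-disubstituted styrene.

**Step 4**
Reactants: 6 chlorobis(trimethylsilyl)methane; 7 2-bromopropene
Product: 9 (2-methylprop-2-ene-1,1-diyl)bis(trimethylsilane), via Grignard reagent 8 (not isolated)
Conditions: Mg, THF, reflux; then 7, NiCl2(dppp) (cat.), THF, 0 °C to rt
Reagents that add atoms: none
Why: The Kumada–Corriu coupling of an α-silylalkyl Grignard reagent, which cannot undergo β-hydride loss, with an alkenyl bromide is the standard entry to allylsilanes and fixes both silyl groups on the same carbon without regiochemical ambiguity.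

**Step 5**
Reactants: 10 propyne; 11 trichloroacetyl chloride
Product: 13 4,4-dichloro-3-methylcyclobut-2-en-1-one, via dichloroketene 12 (not isolated)
Conditions: Zn–Cu couple, Et2O, 0 °C to rt
Reagents that add atoms: none
Why: In the thermal [2+2] cycloaddition of dichloroketene to an alkyne, the ketene carbonyl carbon bonds to the terminal alkyne carbon because the developing vinyl cation is best placed on the methyl-bearing carbon, which fixes the 3-methyl pattern.

**Step 6**
Reactants: 13 4,4-dichloro-3-methylcyclobut-2-en-1-one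
Product: 14 3-methylcyclobut-2-en-1-one
Conditions: Zn, AcOH, TMEDA, EtOH, 0 °C to rt
Reagents that add atoms: none
Why: The reductive dechlorination of an α,α-dichloroketone by zinc in buffered acetic acid runs through zinc enolates and removes both temporary chlorine atoms without reducing the enone.

**Step 7**
Reactants: 14 3-methylcyclobut-2-en-1-one
Product: 16 2-bromo-3-methylcyclobut-2-en-1-one, via dibromide 15 (not isolated)
Conditions: Br2, CH2Cl2, −78 to 0 °C; then Et3N, 0 °C
Reagents that add atoms: bromine, BrBr
Why: Bromine addition followed by E1cB loss of HBr (α-bromination of an enone) installs a removable α-substituent that makes the two flanks of the carbonyl group sterically unequal for step 8.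

**Step 8**
Reactants: 16 2-bromo-3-methylcyclobut-2-en-1-one
Product: 17 (1S)-2-bromo-1,3-dimethylcyclobut-2-en-1-ol
Conditions: Me2Zn, Ti(OiPr)4, trans-1,2-bis(hydroxycamphorsulfonamido)cyclohexane (HOCSAC, cat.), toluene–hexane, 0 °C to rt; aq. work-up
Reagents that add atoms: dimethylzinc, C[Zn]C
Why: The titanium-mediated catalytic asymmetric 1,2-addition of a dialkylzinc to a ketone is known to give tertiary allylic alcohols from cyclic 2-substituted enones; the chiral titanium complex tells the bromoalkene flank from the CH2 flank and so sets C4 as (S).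

**Step 9**
Reactants: 17 (1S)-2-bromo-1,3-dimethylcyclobut-2-en-1-ol
Product: 19 (1S)-1,3-dimethylcyclobut-2-en-1-ol, via dilithio intermediate 18 (not isolated)
Conditions: t-BuLi (3.1 equiv), Et2O, −78 °C; then H2O–THF, −78 °C
Reagents that add atoms: none
Why: Bromine–lithium exchange on the lithium alkoxide and cold protonation replace the auxiliary bromine by hydrogen without moving the alkene, the low temperature holds back electrocyclic opening of the cyclobutenolate, and C4 is not involved.

**Step 10**
Reactants: 19 (1S)-1,3-dimethylcyclobut-2-en-1-ol; 20 (diethoxyphosphoryl)acetic acid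
Product: 21 (1S)-1,3-dimethylcyclobut-2-en-1-yl (diethoxyphosphoryl)acetate
Conditions: DCC, DMAP (cat.), CH2Cl2, 0 °C; chromatography on Et3N-deactivated silica, cold storage
Reagents that add atoms: none
Why: The Steglich esterification of phosphonoacetic acids runs through a ketene-like acyl donor and therefore acylates tertiary alcohols, and it works under neutral conditions, so the C4–O bond is never ionised to the symmetrical cyclobutenyl cation and C4 keeps its configuration.

**Step 11**
Reactants: 21 (1S)-1,3-dimethylcyclobut-2-en-1-yl (diethoxyphosphoryl)acetate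
Product: 26 (4aS,7aS)-3-methoxy-3,4a-dimethyltetrahydrofuro[3,2-c][1,2]dioxin-6(3H)-one (cis-fused; both epimers at ketal carbon C6), via carbonyl oxide aldehyde 22 (not isolated), via hydroperoxy ketal aldehyde 23 (not isolated), via dioxanol 24 (not isolated), via butenolide hydroperoxide 25 (not isolated)
Conditions: O3, CH2Cl2–MeOH (3:1), NaHCO3, −78 °C; N2 purge; then MeCN, LiCl, iPr2NEt, −20 °C to rt
Reagents that add atoms: ozone, [O-][O+]=O; methanol, CO
Why: Proposed new method: ozone adds to the strained C3=C6 bond of 21 and Criegee cycloreversion should place the carbonyl oxide on the methyl-bearing C6 (22, the more substituted terminus and the one remote from the electron-withdrawing C4 acyloxy group), methanol traps it as hydroperoxy ketal 23, and the OOH group rests on the C3 aldehyde as dioxanol 24 (6-exo-trig), so that O–O now stands where the ring C=C bond was. LiCl and iPr2NEt then drain the open form 23 through an intramolecular Horner–Wadsworth–Emmons olefination (five-membered ring B, closed by forming C2=C3) to butenolide 25, whose peroxide terminus adds to C3 in a 6-exo-trig oxa-Michael reaction and closes ring A of 26. The closest known reaction types are the ozonolysis of cycloalkenes in methanol to alkoxy hydroperoxide carbonyl compounds, the phosphonoacetate route from α-acyloxy carbonyl compounds to butenolides, and the amine-promoted cyclisation of alkoxy hydroperoxides onto unsaturated esters to give 1,2-dioxanes; what is new is their telescoping into one ring expansion from four to six atoms. C3 is controlled by C4, because the C5–C6 arm that carries the peroxide is fixed on one face of the planar butenolide and only the cis-fused bicycle can form, while the C6 ketal centre is left uncontrolled on purpose since step 12 erases it. The step needs the olefination to outrun base-induced fragmentation of 24 to a C3 carboxylic acid, which the five-membered intramolecular closure, the non-enolisable aldehyde and the mild lithium-assisted base should secure, and no other C=C bond competes for ozone.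

**Step 12**
Reactants: 26 (4aS,7aS)-3-methoxy-3,4a-dimethyltetrahydrofuro[3,2-c][1,2]dioxin-6(3H)-one; 9 (2-methylprop-2-ene-1,1-diyl)bis(trimethylsilane)
Product: 27 (3R,4aS,7aS)-3,4a-dimethyl-3-[(2E)-2-methyl-3-(trimethylsilyl)prop-2-en-1-yl]tetrahydrofuro[3,2-c][1,2]dioxin-6(3H)-one
Conditions: TMSOTf (cat.), CH2Cl2, −78 to −40 °C
Reagents that add atoms: none
Why: In this Hosomi–Sakurai allylation of a cyclic peroxyketal through its peroxycarbenium ion, the ion should react in the half-chair with the C4–O bond pseudoaxial and the C4 methyl pseudoequatorial, axial attack on the face of that oxygen avoids a syn-axial clash with the C4 methyl group and sets C6 as (R) from either ketal epimer, and anti-SE2' loss of one silyl group leaves the (E)-vinylsilane.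

**Step 13**
Reactants: 27 the (E)-vinylsilane lactone
Product: 28 (3R,4aS,7aS)-3-[(2E)-3-iodo-2-methylprop-2-en-1-yl]-3,4a-dimethyltetrahydrofuro[3,2-c][1,2]dioxin-6(3H)-one
Conditions: NIS, MeCN, 0 °C to rt, dark
Reagents that add atoms: N-iodosuccinimide, O=C1CCC(=O)N1I
Why: Electrophilic iododesilylation (ipso substitution through the β-silyl cation) in acetonitrile proceeds with retention of alkene geometry and touches neither the dialkyl peroxide nor the lactone.

**Step 14**
Reactants: 28 the (E)-vinyl iodide lactone; 5 the (1E,6E)-dienylboronate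
Product: 29 plakortolide H, (3R,4aS,7aS)-3,4a-dimethyl-3-[(2E,4E,9E)-2-methyl-10-phenyldeca-2,4,9-trien-1-yl]tetrahydrofuro[3,2-c][1,2]dioxin-6(3H)-one
Conditions: Pd(dppf)Cl2 (cat.), K3PO4 (aq.), THF, rt, degassed
Reagents that add atoms: none
Why: The Suzuki–Miyaura coupling of two stereodefined alkenyl partners is stereoretentive at both ends, palladium-catalysed couplings of iodoalkenyl dialkyl peroxides are a known class that leaves the O–O bond intact, and the mild base at room temperature touches no stereocentre.

**Compound list**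
1 | hex-5-yn-1-ol | OCCCCC#C | starting material
2 | hex-5-ynal | O=CCCCC#C | intermediate
3 | diethyl benzylphosphonate | CCOP(=O)(Cc1ccccc1)OCC | starting material
4 | [(1E)-hept-1-en-6-yn-1-yl]benzene | C#CCCC/C=C/c1ccccc1 | intermediate
5 | 4,4,5,5-tetramethyl-2-[(1E,6E)-7-phenylhepta-1,6-dien-1-yl]-1,3,2-dioxaborolane | CC1(C)OB(/C=C/CCC/C=C/c2ccccc2)OC1(C)C | intermediate
6 | chlorobis(trimethylsilyl)methane | C[Si](C)(C)C(Cl)[Si](C)(C)C | starting material
7 | 2-bromopropene | CC(Br)=C | starting material
8 | [bis(trimethylsilyl)methyl]magnesium chloride | C[Si](C)(C)C([Mg]Cl)[Si](C)(C)C | intermediate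
9 | (2-methylprop-2-ene-1,1-diyl)bis(trimethylsilane) | C=C(C)C([Si](C)(C)C)[Si](C)(C)C | intermediate
10 | propyne | CC#C | starting material
11 | trichloroacetyl chloride | ClC(=O)C(Cl)(Cl)Cl | starting material
12 | dichloroketene | ClC(Cl)=C=O | intermediate
13 | 4,4-dichloro-3-methylcyclobut-2-en-1-one | CC1=CC(=O)C1(Cl)Cl | intermediate
14 | 3-methylcyclobut-2-en-1-one | CC1=CC(=O)C1 | intermediate
15 | 2,3-dibromo-3-methylcyclobutan-1-one | CC1(Br)CC(=O)C1Br | intermediate
16 | 2-bromo-3-methylcyclobut-2-en-1-one | CC1=C(Br)C(=O)C1 | intermediate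
17 | (1S)-2-bromo-1,3-dimethylcyclobut-2-en-1-ol | CC1=C(Br)[C@@](C)(O)C1 | intermediate
18 | lithium (1S)-2-lithio-1,3-dimethylcyclobut-2-en-1-olate | CC1=C([Li])[C@@](C)(O[Li])C1 | intermediate
19 | (1S)-1,3-dimethylcyclobut-2-en-1-ol | CC1=C[C@@](C)(O)C1 | intermediate
20 | (diethoxyphosphoryl)acetic acid | OC(=O)CP(=O)(OCC)OCC | starting material
21 | (1S)-1,3-dimethylcyclobut-2-en-1-yl (diethoxyphosphoryl)acetate | CC1=C[C@@](C)(OC(=O)CP(=O)(OCC)OCC)C1 | intermediate
22 | (2S)-2-methyl-1-oxopentan-2-yl (diethoxyphosphoryl)acetate carrying the carbonyl oxide group at chain carbon 4 (C6) | CC(=[O+][O-])C[C@](C)(OC(=O)CP(=O)(OCC)OCC)C=O | intermediate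
23 | (2S)-4-hydroperoxy-4-methoxy-2-methyl-1-oxopentan-2-yl (diethoxyphosphoryl)acetate | COC(C)(OO)C[C@](C)(OC(=O)CP(=O)(OCC)OCC)C=O | intermediate
24 | (4S)-3-hydroxy-6-methoxy-4,6-dimethyl-1,2-dioxan-4-yl (diethoxyphosphoryl)acetate (anomers at C3 and C6) | COC1(C)C[C@](C)(OC(=O)CP(=O)(OCC)OCC)C(O)OO1 | intermediate
25 | (5S)-5-(2-hydroperoxy-2-methoxypropyl)-5-methylfuran-2(5H)-one | COC(C)(OO)C[C@]1(C)OC(=O)C=C1 | intermediate
26 | (4aS,7aS)-3-methoxy-3,4a-dimethyltetrahydrofuro[3,2-c][1,2]dioxin-6(3H)-one (both ketal epimers) | COC1(C)C[C@]2(C)OC(=O)C[C@@H]2OO1 | intermediate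
27 | (3R,4aS,7aS)-3,4a-dimethyl-3-[(2E)-2-methyl-3-(trimethylsilyl)prop-2-en-1-yl]tetrahydrofuro[3,2-c][1,2]dioxin-6(3H)-one | C/C(=C\[Si](C)(C)C)C[C@]1(C)C[C@]2(C)OC(=O)C[C@@H]2OO1 | intermediate
28 | (3R,4aS,7aS)-3-[(2E)-3-iodo-2-methylprop-2-en-1-yl]-3,4a-dimethyltetrahydrofuro[3,2-c][1,2]dioxin-6(3H)-one | C/C(=C\I)C[C@]1(C)C[C@]2(C)OC(=O)C[C@@H]2OO1 | intermediate
29 | plakortolide H | C/C(=C\C=C\CCC/C=C/c1ccccc1)C[C@]1(C)C[C@]2(C)OC(=O)C[C@@H]2OO1 | target

Total step count: 14. Longest linear sequence: 10 steps (steps 5 to 14).

**Steps most likely to fail**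

1. **Step 11.**
   - Possible failure: material may be lost by base-induced fragmentation of the peroxyhemiacetal, by internal redox between hydroperoxide and aldehyde, or by cycloreversion in the wrong sense.
   - Fallback: it uses known chemistry, takes the peroxide from H2O2 instead of ozone, sets out from 21 and comes back at 26. Ozonolysis of 21 in CH2Cl2 at −78 °C with Me2S work-up gives (2S)-2-methyl-1,4-dioxopentan-2-yl (diethoxyphosphoryl)acetate F1. LiCl and iPr2NEt in MeCN close it to (5S)-5-methyl-5-(2-oxopropyl)furan-2(5H)-one F2. Urea–H2O2 and catalytic Sc(OTf)3 in MeOH turn the ketone into hydroperoxy ketal 25, and Et2NH in CF3CH2OH cyclises 25 to 26.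

2. **Step 12.**
   - Possible failure: attack of the hindered gem-disilane may be slow, the peroxycarbenium ion may lose a proton, the Lewis acid may induce O–O heterolysis, or facial selectivity may be poor.
   - Fallback: it sets out from 26 and comes back at 29.
     - Core half: 3-methylbut-2-enal, TMSCl and Et3N give {[(1E)-3-methylbuta-1,3-dien-1-yl]oxy}trimethylsilane F3, a much more reactive π-nucleophile. Its vinylogous Mukaiyama reaction with 26 (TMSOTf, CH2Cl2, −78 °C) forms C6–C7 and gives (2E)-4-[(3R,4aS,7aS)-3,4a-dimethyl-6-oxotetrahydrofuro[3,2-c][1,2]dioxin-3-yl]-3-methylbut-2-enal F4.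
     - Side-chain half: tetrahydro-2H-pyran-2-ol and 3 (NaH, THF) give (5E)-6-phenylhex-5-en-1-ol F5. A Mitsunobu reaction with 1-phenyl-1H-tetrazole-5-thiol gives 1-phenyl-5-{[(5E)-6-phenylhex-5-en-1-yl]sulfanyl}-1H-tetrazole F6. (NH4)6Mo7O24 and H2O2 give 1-phenyl-5-{[(5E)-6-phenylhex-5-en-1-yl]sulfonyl}-1H-tetrazole F7.
     - Union: Julia–Kocienski olefination of F4 with premetalated F7 (KHMDS, THF, −78 °C) builds the (E)-C10=C11 bond and delivers 29.

3. **Step 8.**
   - Possible failure: enantiofacial discrimination on the small ring may be poor, or the metal cyclobutenolate may open electrocyclically during the long addition.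
   - Fallback: it uses resolution instead of asymmetric catalysis, without the bromine detour, sets out from 14 and comes back at 21. MeMgBr with CeCl3 in THF at −78 °C adds to 14 to give racemic 1,3-dimethylcyclobut-2-en-1-ol F8. DCC and DMAP with 20 give racemic 1,3-dimethylcyclobut-2-en-1-yl (diethoxyphosphoryl)acetate F9. Preparative HPLC on a chiral stationary phase separates the (S)-ester 21.

**Further compounds**
F1 | step 11 | (2S)-2-methyl-1,4-dioxopentan-2-yl (diethoxyphosphoryl)acetate | CC(=O)C[C@](C)(OC(=O)CP(=O)(OCC)OCC)C=O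
F2 | step 11 | (5S)-5-methyl-5-(2-oxopropyl)furan-2(5H)-one | CC(=O)C[C@]1(C)OC(=O)C=C1
F3 | step 12 | {[(1E)-3-methylbuta-1,3-dien-1-yl]oxy}trimethylsilane | C=C(C)/C=C/O[Si](C)(C)C
F4 | step 12 | (2E)-4-[(3R,4aS,7aS)-3,4a-dimethyl-6-oxotetrahydrofuro[3,2-c][1,2]dioxin-3-yl]-3-methylbut-2-enal | C/C(=C\C=O)C[C@]1(C)C[C@]2(C)OC(=O)C[C@@H]2OO1
F5 | step 12 | (5E)-6-phenylhex-5-en-1-ol | OCCCC/C=C/c1ccccc1
F6 | step 12 | 1-phenyl-5-{[(5E)-6-phenylhex-5-en-1-yl]sulfanyl}-1H-tetrazole | S(CCCC/C=C/c1ccccc1)c1nnnn1-c1ccccc1
F7 | step 12 | 1-phenyl-5-{[(5E)-6-phenylhex-5-en-1-yl]sulfonyl}-1H-tetrazole | O=S(=O)(CCCC/C=C/c1ccccc1)c1nnnn1-c1ccccc1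
F8 | step 8 | racemic 1,3-dimethylcyclobut-2-en-1-ol | CC1=CC(C)(O)C1
F9 | step 8 | racemic 1,3-dimethylcyclobut-2-en-1-yl (diethoxyphosphoryl)acetate | CC1=CC(C)(OC(=O)CP(=O)(OCC)OCC)C1
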